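## The problem

1. Atoms are numbered C1 (terminal =CH2) to C19 (benzylic CH2) along the chain, and C20 is the chloromethine carbon on C18. The only ring is the phenyl group on C19, so no ring can relay or lock stereochemistry.
2. The six stereocentres (4R,5R,10R,11R,13R,16R, all six substituents on one face of the zigzag chain) form three clusters: C4-OH/C5-Me, C10-OH/C11-Me/C13-Me and C16-OH. The clusters are insulated from each other by C6–C9 and by C14–C15.
3. Inside a cluster a methyl-bearing carbon can steer its neighbour (C5 to C4 and C11 to C10, both in the Felkin sense). No cluster can control another, and remote epimers will not separate, so each cluster needs its own source of absolute configuration in high purity.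
4. The hardest element is C18=C20. It is a trisubstituted chloroalkene whose two carbon substituents, C17H2 and C19H2, are both methylene groups, so olefination of a C18 ketone has nothing to choose between, yet the target needs Cl cis to C17 (Z).
5. C16, the most isolated stereocentre, sits right next to this alkene.
6. The feature that opens the problem is the array O–C16–C17–C18(=C20HCl). C16 is homoallylic to the chloroalkene, which is the retron of an allyl transfer with allylic transposition from a CH2(17)=C18(CH2Ph)–C20HCl–B unit. In that unit one sp3 centre (C20) can encode both the C16 configuration and the alkene geometry.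
7. A second feature is a hidden repeat: C1–C6 and C7–C12 are the same unit CH2=CH–CH2–CH(OH)–CH(CH3)–CH2 with the same (R,R) sense, C7=C8 being saturated in the target.
8. C1=C2 and the vinyl chloride rule out hydrogenation, dissolving metals and free radicals at C6 (5-hexenyl cyclisation) late in the route. Strong acid or base could move C18=C20 into conjugation with the phenyl ring.

## Retrosynthesis

**C16–C17 (key cut).**
- Target 31 comes from its 4,10-bis-silyl ether 30 by desilylation.
- In 30 the C16–C17 bond is cut and the double bond is moved back from C18=C20 to C17=C18. This gives aldehyde 20 (C1–C16) and the (R)-α-chloroallylboronic ester 28 (C17–C20 plus benzyl).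
- The neighbouring cuts are poorer. C17–C18 needs a C17 organometallic with a β-oxygen, C18=C20 is the unbiased olefination, and C15–C16 leaves the alkene problem untouched.
- This single cut removes the most isolated stereocentre, the alkene geometry and the last fragment union. Aldehyde 20 has nothing near its carbonyl group, and 28 has one stereocentre in its carbon skeleton.
- The forward reaction must run through one chair with Cl axial, and C20 must keep its configuration until then.

**Insertion of C20 between boron and C18.**
- Removing C20 from 28 leads to alkenylboronic ester 26 of a C2-symmetric diol.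
- Forward, a Matteson homologation through borate 27 brings in C20 with its chlorine, and the diol decides which chloride is displaced.
- Allylic chlorination of an allylboron compound would offer neither regio- nor enantiocontrol.
- The carbon skeleton of 26 is achiral. It comes by halogen–lithium exchange and borylation (24, 25) from bromide 23.
- Bromide 23 is made by forming the C19–phenyl bond from 21 and 22.

**C16 as a masked aldehyde.**
- The formyl group of 20 is traced through epoxide 19 to the isopropylidene end (C16=CMe2) of diene 18.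
- This mask needs no protecting-group steps and is inert to hindered boranes, organoaluminium reagents and palladium.
- It carries two more alkyl groups than C1=C2, so a peracid should find it selectively.
- The forward steps only have to keep C1=C2 intact.

**C6–C7.**
- Diene 18 is cut in the tetramethylene spacer into bromide 8 (C1–C6) and alkene 16 (C7–C16 plus the mask).
- This cut uses the hidden repeat. The C7=C8 alkene of 16 arrives for free with the allylation that sets C10, and it becomes the nucleophile (borane 17).
- No hydrogenation is needed, as it would be after a Wittig or metathesis union, so C1=C2 survives.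
- Cuts at C7–C8 or C8–C9 would need extra carbons added to either half.
- The forward reaction is an sp3–sp3 Suzuki–Miyaura coupling on a β-branched primary bromide.

**C3–C4 and C9–C10.**
- Both carbinols are homoallylic, so 5 (on the way to 8 through 6 and 7) and 15 (on the way to 16) come from α-methyl aldehydes 3 and 13.
- Both use the same Brown allylboration with the same reagent enantiomer (adducts 4 and 14).
- In both cases the required syn relation is also the Felkin one, so reagent and substrate agree.
- Aldehyde 3 is two steps from Roche ester 1 (through 2), which supplies C5.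

**C11–CH3, C10–O and C10=C11.**
- Aldehyde 13 comes from alcohol 12.
- In 12 the C11 methyl group and the C10 oxygen are removed together, which leaves terminal alkene 10. Forward, this is a ZACA reaction through alane 11, followed by oxidation.
- Because C13 is already fixed, an error at C11 gives a 1,3-diastereomer next door, not a remote epimer.
- Diene 10 is the methylenation product of (R)-citronellal 9, whose carbons map on C11–C16, whose stereocentre is C13, and whose isopropylidene group is the C16 mask.

## Roads not taken

**Alternative 1: (the obvious route) cut C18=C20.**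
- The forward key step is chloromethylenation of the protected β-hydroxy ketone A1 with a chloromethylene ylide. C16 is set beforehand by an aldol or allylation step.
- C18 is flanked by two CH2 groups of nearly equal size, so the betaine or oxaphosphetane has no bias and an E/Z mixture must be expected at the last stage.
- A1 is a benzyl ketone with a β-silyloxy group. The basic ylide can enolise it and trigger β-elimination.
- C16 and the alkene cost separate steps, whereas the chosen plan sets both in the step that joins the fragments.

**Alternative 2: cut C18–C19 and C20–Cl from terminal alkyne A2.**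
- The forward key step is syn-benzylmetalation of A2, followed by chlorination of the alkenyl metal with retention.
- Syn addition places the new benzyl group and the metal, and hence Cl, cis to each other. The product is therefore the E isomer A3, the wrong geometry.
- The correct isomer would require adding C17 as the nucleophile to a benzyl-substituted alkyne. That means a C17 organometallic with a β-oxygen, which eliminates.
- C16 again needs its own asymmetric step.

**Alternative 3: cut C7–C8.**
- The forward key step is a mixed Kolbe electrolysis (or a related double decarboxylative radical coupling) of acids A4 and A5.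
- Two primary radicals of equal character couple statistically, so two costly chiral acids are largely lost to homodimers.
- The C7 radical carries C1=C2 within reach of 6-exo cyclisation, and the electron-rich C16 alkene of A5 is itself oxidisable at the anode.
- Each acid also needs extra carbons and oxidation steps. The chosen C6–C7 coupling uses the alkene of 16 and the bromide of 8 as they stand.

Key step: step 18

Assumption: enantiopure (R)-Roche ester and synthetic-grade (R)-citronellal of high enantiomeric purity are used, because C5 and C13 cannot be upgraded later in the route.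

## Steps

Step 1
Reactants: 1 methyl (R)-3-hydroxy-2-methylpropanoate ((R)-Roche ester)
Product: 2 methyl (R)-3-(tert-butyldimethylsilyloxy)-2-methylpropanoate
Conditions: TBSCl, imidazole, DMF, 0 °C to rt
Reagents that add atoms: tert-butyldimethylsilyl chloride, CC(C)(C)[Si](C)(C)Cl
Why: Standard silylation of a primary alcohol; the stereocentre (future C5) is not touched.

Step 2
Reactants: 2 methyl (R)-3-(tert-butyldimethylsilyloxy)-2-methylpropanoate
Product: 3 (R)-3-(tert-butyldimethylsilyloxy)-2-methylpropanal
Conditions: DIBAL-H, CH2Cl2, −78 °C; aq. Rochelle salt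
Reagents that add atoms: none
Why: Partial ester reduction through a tetrahedral aluminate that is stable at low temperature, a routine operation on silylated Roche ester; the aldehyde is used at once to avoid epimerisation at C5.

Step 3
Reactants: 3 (R)-3-(tert-butyldimethylsilyloxy)-2-methylpropanal
Product: 5 (2R,3R)-1-(tert-butyldimethylsilyloxy)-2-methylhex-5-en-3-ol, via borinate adduct 4 (not isolated)
Conditions: (+)-Ipc2BOMe [(−)-α-pinene series], allylMgBr, Et2O, 0 °C to rt; 3, −78 °C; NaOH, H2O2
Reagents that add atoms: allylmagnesium bromide, C=CC[Mg]Br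
Why: Brown allylboration through a chair transition state; the (−)-α-pinene-derived reagent attacks the Re face and sets 4R. The 4,5-syn product is also the Felkin product, so reagent and substrate control reinforce each other.

Step 4
Reactants: 5 (2R,3R)-1-(tert-butyldimethylsilyloxy)-2-methylhex-5-en-3-ol
Product: 6 (4R,5R)-4,6-bis(tert-butyldimethylsilyloxy)-5-methylhex-1-ene
Conditions: TBSOTf, 2,6-lutidine, CH2Cl2, 0 °C
Reagents that add atoms: tert-butyldimethylsilyl triflate, CC(C)(C)[Si](C)(C)OS(=O)(=O)C(F)(F)F
Why: Silylation of a hindered secondary alcohol with the reactive triflate; no stereocentre is affected.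

Step 5
Reactants: 6 (4R,5R)-4,6-bis(tert-butyldimethylsilyloxy)-5-methylhex-1-ene
Product: 7 (2R,3R)-3-(tert-butyldimethylsilyloxy)-2-methylhex-5-en-1-ol
Conditions: HF·pyridine, pyridine, THF, 0 °C
Reagents that add atoms: none
Why: Buffered fluoride removes the less hindered primary silyl ether faster than the secondary one, a well-used differentiation.

Step 6
Reactants: 7 (2R,3R)-3-(tert-butyldimethylsilyloxy)-2-methylhex-5-en-1-ol
Product: 8 (4R,5S)-6-bromo-4-(tert-butyldimethylsilyloxy)-5-methylhex-1-ene
Conditions: CBr4, PPh3, CH2Cl2, 0 °C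
Reagents that add atoms: carbon tetrabromide, BrC(Br)(Br)Br
Why: Appel bromination by SN2 at the primary carbon C6. C5 keeps its spatial arrangement and only its CIP descriptor changes.

Step 7
Reactants: 9 (R)-citronellal
Product: 10 (R)-4,8-dimethylnona-1,7-diene
Conditions: Ph3PCH3Br, KOt-Bu, THF, 0 °C to rt
Reagents that add atoms: methyltriphenylphosphonium bromide, C[P+](c1ccccc1)(c1ccccc1)c1ccccc1.[Br-]
Why: Wittig methylenation creates C10=C11; the stereocentre (C13) is β to the carbonyl group and cannot epimerise.

Step 8
Reactants: 10 (R)-4,8-dimethylnona-1,7-diene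
Product: 12 (2R,4R)-2,4,8-trimethylnon-7-en-1-ol, via dimethylalkylalane 11 (not isolated)
Conditions: Me3Al, (−)-(NMI)2ZrCl2 (5 mol %, the enantiomer that turns 1-alkenes into (R)-2-methylalkylalanes), MAO (cat.), CH2Cl2, 0 °C to rt; O2, 0 °C; aq. HCl
Reagents that add atoms: trimethylaluminium, C[Al](C)C; dioxygen, O=O
Why: ZACA reaction, in which the chiral zirconocene adds CH3 to C11 and Al to C10 of the terminal alkene only (the trisubstituted alkene is inert); the C–Al bond is then oxidised with retention. C11 is set by the catalyst, and since C13 is fixed the wrong-face product is the 2,4-anti diastereomer, removable by chromatography at the alcohol stage.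

Step 9
Reactants: 12 (2R,4R)-2,4,8-trimethylnon-7-en-1-ol
Product: 13 (2R,4R)-2,4,8-trimethylnon-7-enal
Conditions: Dess–Martin periodinane, CH2Cl2, 0 °C to rt
Reagents that add atoms: none
Why: Dess–Martin oxidation is mild and non-basic, so the α-stereocentre C11 and the alkene are preserved.

Step 10
Reactants: 13 (2R,4R)-2,4,8-trimethylnon-7-enal
Product: 15 (4R,5R,7R)-5,7,11-trimethyldodeca-1,10-dien-4-ol, via borinate adduct 14 (not isolated)
Conditions: (+)-Ipc2BOMe [(−)-α-pinene series], allylMgBr, Et2O, 0 °C to rt; 13, −78 °C; NaOH, H2O2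
Reagents that add atoms: allylmagnesium bromide, C=CC[Mg]Br
Why: Same Brown allylboration as in step 3: Re-face attack sets 10R, and the 10,11-syn product is again the Felkin (matched) one. The new allyl group is C7–C9 and will serve as the coupling handle.

Step 11
Reactants: 15 (4R,5R,7R)-5,7,11-trimethyldodeca-1,10-dien-4-ol
Product: 16 (4R,5R,7R)-4-(tert-butyldimethylsilyloxy)-5,7,11-trimethyldodeca-1,10-diene
Conditions: TBSOTf, 2,6-lutidine, CH2Cl2, 0 °C
Reagents that add atoms: tert-butyldimethylsilyl triflate, CC(C)(C)[Si](C)(C)OS(=O)(=O)C(F)(F)F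
Why: Routine silylation of the secondary alcohol so that it interferes neither with the borane nor with the later oxidations.

Step 12
Reactants: 16 (4R,5R,7R)-4-(tert-butyldimethylsilyloxy)-5,7,11-trimethyldodeca-1,10-diene; 8 (4R,5S)-6-bromo-4-(tert-butyldimethylsilyloxy)-5-methylhex-1-ene
Product: 18 (4R,5R,10R,11R,13R)-4,10-bis(tert-butyldimethylsilyloxy)-5,11,13,17-tetramethyloctadeca-1,16-diene, via B-alkyl-9-BBN 17 (not isolated)
Conditions: 16, 9-BBN (1.05 equiv), THF, 0 °C to rt; then K3PO4·H2O, Pd(OAc)2 (4 mol %), PCy3 (8 mol %), 8, THF, rt to 40 °C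
Reagents that add atoms: none
Why: 9-BBN hydroborates only the monosubstituted C7=C8 alkene of 16, and the hydrated base destroys residual B–H before 8 is added. The alkyl–alkyl Suzuki–Miyaura coupling with a bulky trialkylphosphine proceeds by SN2-type oxidative addition (no C6 radical). The coordinatively saturated bis-phosphine alkylpalladium species should resist both β-hydride elimination and insertion of C1=C2.

Step 13
Reactants: 18 (4R,5R,10R,11R,13R)-4,10-bis(tert-butyldimethylsilyloxy)-5,11,13,17-tetramethyloctadeca-1,16-diene
Product: 19 16,17-epoxide of 18 (mixture of C16 epimers, of no consequence)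
Conditions: mCPBA (1.0 equiv), CH2Cl2, 0 °C
Reagents that add atoms: 3-chloroperbenzoic acid, OOC(=O)c1cccc(Cl)c1
Why: Prilezhaev epoxidation is governed by alkene nucleophilicity, so the trisubstituted C16 alkene reacts far faster than monosubstituted C1=C2.

Step 14
Reactants: 19 16,17-epoxide of 18
Product: 20 (4R,6R,7R,12R,13R)-7,13-bis(tert-butyldimethylsilyloxy)-4,6,12-trimethylhexadec-15-enal (C1–C16 aldehyde)
Conditions: H5IO6, THF–Et2O, 0 °C
Reagents that add atoms: none
Why: Periodic acid opens the epoxide and cleaves the resulting glycol in one operation, releasing the C16 aldehyde and acetone. Secondary silyl ethers and the terminal alkene tolerate the short cold exposure.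

Step 15
Reactants: 21 2,3-dibromopropene; 22 phenylmagnesium bromide
Product: 23 (2-bromoallyl)benzene
Conditions: CuI (5 mol %), THF, 0 °C to rt
Reagents that add atoms: none
Why: Allylic substitution of the reactive allylic bromide by the Grignard reagent. SN2 and SN2′ attack give the same product, and the vinylic bromide is untouched.

Step 16
Reactants: 23 (2-bromoallyl)benzene
Product: 26 (4S,5S)-4,5-dicyclohexyl-2-(3-phenylprop-1-en-2-yl)-1,3,2-dioxaborolane, via alkenyllithium 24 (not isolated), via diisopropyl alkenylboronate 25 (not isolated)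
Conditions: t-BuLi (2 equiv), Et2O, −78 °C; B(Oi-Pr)3, −78 °C to rt; HCl·Et2O (1 equiv), 0 °C; (S,S)-1,2-dicyclohexylethane-1,2-diol, rt
Reagents that add atoms: triisopropyl borate, CC(C)OB(OC(C)C)OC(C)C; (S,S)-1,2-dicyclohexylethane-1,2-diol, O[C@@H](C1CCCCC1)[C@@H](O)C1CCCCC1
Why: Bromine–lithium exchange at −78 °C is faster than proton transfer from the benzylic position. Borylation and transesterification with the diol are standard and driven by formation of the five-membered ring.

Step 17
Reactants: 26 (4S,5S)-4,5-dicyclohexyl-2-(3-phenylprop-1-en-2-yl)-1,3,2-dioxaborolane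
Product: 28 (4S,5S)-2-[(1R)-2-benzyl-1-chloroprop-2-en-1-yl]-4,5-dicyclohexyl-1,3,2-dioxaborolane, via dichloromethylborate 27 (not isolated)
Conditions: CH2Cl2, n-BuLi, THF, −100 °C; 26; ZnCl2, −100 °C to rt; pentane extraction, used without chromatography
Reagents that add atoms: dichloromethane, ClCCl
Why: Matteson asymmetric homologation, in which the carbenoid adds to boron and the alkenyl group migrates with loss of the chloride selected by the C2-symmetric diol. (R,R)-diols give (αS)-chloro boronic esters, so the (S,S)-diol gives (R)-C20. ZnCl2 speeds up the shift and binds the chloride that could epimerise 28.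

Step 18
Reactants: 20 C1–C16 aldehyde; 28 (4S,5S)-2-[(1R)-2-benzyl-1-chloroprop-2-en-1-yl]-4,5-dicyclohexyl-1,3,2-dioxaborolane
Product: 30 (4R,5R,10R,11R,13R,16R)-4,10-bis(tert-butyldimethylsilyloxy)-18-[(Z)-chloromethylidene]-5,11,13-trimethyl-19-phenylnonadec-1-en-16-ol, via C16 borate ester 29 (not isolated)
Conditions: 28 (1.5 equiv), 4 Å MS, toluene, rt, 2–3 d; then N(CH2CH2OH)3, CH2Cl2, rt
Reagents that add atoms: none
Why: Type I allylboration: the boron of 28 binds the aldehyde oxygen of 20 and the allyl unit is handed over through a closed six-membered chair (B–O–C16–C17–C18–C20), so C16–C17 forms while the double bond shifts to C18=C20 and the C20 stereocentre is consumed. The closest known reaction type is the addition of enantioenriched α-chloroallylboronic esters to aldehydes, which gives (Z)-chloro homoallylic alcohols with transfer of chirality; here the allyl unit merely carries a benzyl group on its central carbon. No ring is closed in the product; the only ring is the transient chair. C16 is controlled by C20: with the C15 chain equatorial and Cl axial, the (R)-C20 reagent can reach only the Si face of 20, which gives 16R. The alkene geometry comes from the same chair, because an axial Cl ends up cis to C17 (Z). The selectivity needed is axial over equatorial Cl, and it is secured by the dipole and hyperconjugative preference of the C–Cl bond, by the clash of an equatorial Cl with the dicyclohexyldioxaborolane and, specific to this substrate, by A(1,2) strain between an equatorial Cl and the C18 benzyl group. The minor chair (Cl equatorial) would give the E alkene together with 16S, a diastereomer that differs in two elements and should be removable by chromatography. The conditions are neutral, so the enolisable aldehyde, the silyl ethers and C1=C2 are not touched, and triethanolamine frees the alcohol and returns the diol.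

Step 19
Reactants: 30 4,10-bis-silyl ether of the target
Product: 31 (4R,5R,10R,11R,13R,16R)-18-[(Z)-chloromethylidene]-5,11,13-trimethyl-19-phenylnonadec-1-ene-4,10,16-triol (CNP0072706.1)
Conditions: aq. HF (48 %), MeCN, 0 °C to rt
Reagents that add atoms: none
Why: Fluoride-driven cleavage of both secondary silyl ethers under mildly acidic conditions, which neither isomerise the skipped chloroalkene nor affect the terminal alkene or any stereocentre.

## Compound list

1 | methyl (R)-3-hydroxy-2-methylpropanoate | COC(=O)[C@H](C)CO | starting material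
2 | methyl (R)-3-(tert-butyldimethylsilyloxy)-2-methylpropanoate | COC(=O)[C@H](C)CO[Si](C)(C)C(C)(C)C | intermediate
3 | (R)-3-(tert-butyldimethylsilyloxy)-2-methylpropanal | O=C[C@H](C)CO[Si](C)(C)C(C)(C)C | intermediate
4 | diisopinocampheylborinate of 5 | C=CC[C@@H](OB([C@H]1C[C@H]2C[C@@H]([C@@H]1C)C2(C)C)[C@H]1C[C@H]2C[C@@H]([C@@H]1C)C2(C)C)[C@H](C)CO[Si](C)(C)C(C)(C)C | intermediate
5 | (2R,3R)-1-(tert-butyldimethylsilyloxy)-2-methylhex-5-en-3-ol | C=CC[C@@H](O)[C@H](C)CO[Si](C)(C)C(C)(C)C | intermediate
6 | (4R,5R)-4,6-bis(tert-butyldimethylsilyloxy)-5-methylhex-1-ene | C=CC[C@@H](O[Si](C)(C)C(C)(C)C)[C@H](C)CO[Si](C)(C)C(C)(C)C | intermediate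
7 | (2R,3R)-3-(tert-butyldimethylsilyloxy)-2-methylhex-5-en-1-ol | C=CC[C@@H](O[Si](C)(C)C(C)(C)C)[C@H](C)CO | intermediate
8 | (4R,5S)-6-bromo-4-(tert-butyldimethylsilyloxy)-5-methylhex-1-ene | C=CC[C@@H](O[Si](C)(C)C(C)(C)C)[C@H](C)CBr | intermediate
9 | (R)-citronellal | O=CC[C@H](C)CCC=C(C)C | starting material
10 | (R)-4,8-dimethylnona-1,7-diene | C=CC[C@H](C)CCC=C(C)C | intermediate
11 | dimethyl[(2R,4R)-2,4,8-trimethylnon-7-en-1-yl]alane | C[Al](C)C[C@H](C)C[C@H](C)CCC=C(C)C | intermediate
12 | (2R,4R)-2,4,8-trimethylnon-7-en-1-ol | OC[C@H](C)C[C@H](C)CCC=C(C)C | intermediate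
13 | (2R,4R)-2,4,8-trimethylnon-7-enal | O=C[C@H](C)C[C@H](C)CCC=C(C)C | intermediate
14 | diisopinocampheylborinate of 15 | C=CC[C@@H](OB([C@H]1C[C@H]2C[C@@H]([C@@H]1C)C2(C)C)[C@H]1C[C@H]2C[C@@H]([C@@H]1C)C2(C)C)[C@H](C)C[C@H](C)CCC=C(C)C | intermediate
15 | (4R,5R,7R)-5,7,11-trimethyldodeca-1,10-dien-4-ol | C=CC[C@@H](O)[C@H](C)C[C@H](C)CCC=C(C)C | intermediate
16 | (4R,5R,7R)-4-(tert-butyldimethylsilyloxy)-5,7,11-trimethyldodeca-1,10-diene | C=CC[C@@H](O[Si](C)(C)C(C)(C)C)[C@H](C)C[C@H](C)CCC=C(C)C | intermediate
17 | B-alkyl-9-BBN from 16 (boron on C7) | C1CC2CCCC(C1)B2CCC[C@@H](O[Si](C)(C)C(C)(C)C)[C@H](C)C[C@H](C)CCC=C(C)C | intermediate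
18 | (4R,5R,10R,11R,13R)-4,10-bis(tert-butyldimethylsilyloxy)-5,11,13,17-tetramethyloctadeca-1,16-diene | C=CC[C@@H](O[Si](C)(C)C(C)(C)C)[C@H](C)CCCC[C@@H](O[Si](C)(C)C(C)(C)C)[C@H](C)C[C@H](C)CCC=C(C)C | intermediate
19 | 16,17-epoxide of 18 (C16 epimers) | C=CC[C@@H](O[Si](C)(C)C(C)(C)C)[C@H](C)CCCC[C@@H](O[Si](C)(C)C(C)(C)C)[C@H](C)C[C@H](C)CCC1OC1(C)C | intermediate
20 | (4R,6R,7R,12R,13R)-7,13-bis(tert-butyldimethylsilyloxy)-4,6,12-trimethylhexadec-15-enal | C=CC[C@@H](O[Si](C)(C)C(C)(C)C)[C@H](C)CCCC[C@@H](O[Si](C)(C)C(C)(C)C)[C@H](C)C[C@H](C)CCC=O | intermediate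
21 | 2,3-dibromopropene | C=C(Br)CBr | starting material
22 | phenylmagnesium bromide | Br[Mg]c1ccccc1 | starting material
23 | (2-bromoallyl)benzene | C=C(Br)Cc1ccccc1 | intermediate
24 | (3-phenylprop-1-en-2-yl)lithium | [Li]C(=C)Cc1ccccc1 | intermediate
25 | diisopropyl (3-phenylprop-1-en-2-yl)boronate | C=C(Cc1ccccc1)B(OC(C)C)OC(C)C | intermediate
26 | (4S,5S)-4,5-dicyclohexyl-2-(3-phenylprop-1-en-2-yl)-1,3,2-dioxaborolane | C=C(Cc1ccccc1)B1O[C@@H](C2CCCCC2)[C@H](C2CCCCC2)O1 | intermediate
27 | lithium (dichloromethyl)(alkenyl)borate of 26 | [Li+].C=C(Cc1ccccc1)[B-]1(C(Cl)Cl)O[C@@H](C2CCCCC2)[C@H](C2CCCCC2)O1 | intermediate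
28 | (4S,5S)-2-[(1R)-2-benzyl-1-chloroprop-2-en-1-yl]-4,5-dicyclohexyl-1,3,2-dioxaborolane | C=C(Cc1ccccc1)[C@H](Cl)B1O[C@@H](C2CCCCC2)[C@H](C2CCCCC2)O1 | intermediate
29 | C16 borate ester of 30 with the dicyclohexyldioxaborolane | C=CC[C@@H](O[Si](C)(C)C(C)(C)C)[C@H](C)CCCC[C@@H](O[Si](C)(C)C(C)(C)C)[C@H](C)C[C@H](C)CC[C@@H](OB1O[C@@H](C2CCCCC2)[C@H](C2CCCCC2)O1)C/C(=C\Cl)Cc1ccccc1 | intermediate
30 | (4R,5R,10R,11R,13R,16R)-4,10-bis(tert-butyldimethylsilyloxy)-18-[(Z)-chloromethylidene]-5,11,13-trimethyl-19-phenylnonadec-1-en-16-ol | C=CC[C@@H](O[Si](C)(C)C(C)(C)C)[C@H](C)CCCC[C@@H](O[Si](C)(C)C(C)(C)C)[C@H](C)C[C@H](C)CC[C@@H](O)C/C(=C\Cl)Cc1ccccc1 | intermediate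
31 | (4R,5R,10R,11R,13R,16R)-18-[(Z)-chloromethylidene]-5,11,13-trimethyl-19-phenylnonadec-1-ene-4,10,16-triol | C=CC[C@@H](O)[C@H](C)CCCC[C@@H](O)[C@H](C)C[C@H](C)CC[C@@H](O)C/C(=C\Cl)Cc1ccccc1 | target

## Step count and risks

Total step count: 19.
Longest linear sequence: 11 steps (1–6, 12–14, 18, 19, from Roche ester 1). The citronellal branch has 10 steps and the boronate branch 5.

**Step 18 (key step).**
- What may go wrong: the chair with equatorial chlorine may compete (loss of Z selectivity together with loss of 16R). Chirality transfer will be incomplete if 28 has partly epimerised before use. The hindered boronic ester may react so slowly that the aldehyde self-condenses.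
- Fallback: it sets out from 20 and returns at 30, and it separates the two tasks.
- A Brown allylboration of 20 uses the 2-benzylallyl reagent of the (+)-α-pinene series, (2-benzylallyl)diisopinocampheylborane F1. F1 is made from (−)-Ipc2BOMe and the Grignard reagent of 2-benzylallyl chloride, and it attacks the Si face. This sets 16R and gives the 1,1-disubstituted homoallylic alcohol F2.
- Hydroxyl-directed epoxidation (VO(acac)2, t-BuOOH) touches only the alkene next to the free C16-OH and gives epoxy alcohol F3.
- Periodic acid cleaves F3 to the β-hydroxy ketone F4, which is protected as its triethylsilyl ether F5.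
- Wittig chloromethylenation of F5 gives an E/Z pair, from which the Z-chloroalkene silyl ether F6 is separated.
- PPTS in methanol removes the triethylsilyl group only, which gives 30.

**Step 12.**
- What may go wrong: oxidative addition to the β-branched bromide may be slow. The C6–palladium species may undergo β-hydride elimination or 5-exo insertion of C1=C2 before transmetalation.
- Fallback: it sets out from 16 (with 8 as partner) and returns at 18, and it replaces palladium by a polar copper-catalysed substitution.
- Hydroboration and oxidation of 16 gives the primary alcohol F7, and Appel bromination gives the primary bromide F8.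
- Magnesium turns F8 into the Grignard reagent F9, which displaces the bromide of 8 under Li2CuCl4 catalysis in THF–NMP.
- No metal ever sits on C6 in this sequence, so cyclisation onto C1=C2 cannot occur.

**Step 17.**
- What may go wrong: chloride-induced epimerisation of the allylic α-chloro boronic ester during warming or work-up, double homologation, or loss of material because 28 cannot be chromatographed.
- Fallback: it sets out from 23 and returns at 30, and it moves the stereocontrol from the reagent to a catalyst.
- Miyaura borylation of 23 gives the pinacol alkenylboronate F10.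
- Homologation with the same carbenoid gives the racemic pinacol α-chloroallylboronate F11, for which epimerisation is irrelevant.
- F11 is used in excess with 20 and the appropriate enantiomer of a bulky BINOL-derived phosphoric acid. The acid activates the boronate, directs Si-face attack, and consumes mainly the matching enantiomer of F11 (kinetic resolution of an α-substituted allylboronate).

**Step 8.**
- What may go wrong: imperfect facial selectivity of the carboalumination, competing hydroalumination, and a difficult separation of the 2,4-anti isomer.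
- Fallback: it sets out from 10 and returns at 12, and it replaces catalyst control by an auxiliary.
- Selective 9-BBN hydroboration and oxidation of the terminal alkene gives (R)-4,8-dimethylnon-7-en-1-ol F12.
- Oxidation (TEMPO, PhI(OAc)2, aq. MeCN) gives (R)-4,8-dimethylnon-7-enoic acid F13.
- Acylation of (R)-4-benzyloxazolidin-2-one through the mixed pivalic anhydride gives the imide F14.
- Evans alkylation (NaHMDS, MeI) sets C11 and gives the methylated imide F15, whose diastereomers are separable.
- LiBH4 releases 12.

## Further compounds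

F1 | step 18 | (2-benzylallyl)diisopinocampheylborane, (+)-α-pinene series | C=C(Cc1ccccc1)CB([C@@H]1C[C@@H]2C[C@H]([C@H]1C)C2(C)C)[C@@H]1C[C@@H]2C[C@H]([C@H]1C)C2(C)C
F2 | step 18 | (16R)-homoallylic alcohol with C18=CH2 (4,10-bis-TBS) | C=CC[C@@H](O[Si](C)(C)C(C)(C)C)[C@H](C)CCCC[C@@H](O[Si](C)(C)C(C)(C)C)[C@H](C)C[C@H](C)CC[C@@H](O)CC(=C)Cc1ccccc1
F3 | step 18 | epoxy alcohol from F2 (epoxide epimers of no consequence) | C=CC[C@@H](O[Si](C)(C)C(C)(C)C)[C@H](C)CCCC[C@@H](O[Si](C)(C)C(C)(C)C)[C@H](C)C[C@H](C)CC[C@@H](O)CC1(Cc2ccccc2)CO1
F4 | step 18 | (16R)-16-hydroxy-18-ketone (4,10-bis-TBS) | C=CC[C@@H](O[Si](C)(C)C(C)(C)C)[C@H](C)CCCC[C@@H](O[Si](C)(C)C(C)(C)C)[C@H](C)C[C@H](C)CC[C@@H](O)CC(=O)Cc1ccccc1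
F5 | step 18 | 16-O-triethylsilyl ether of F4 | C=CC[C@@H](O[Si](C)(C)C(C)(C)C)[C@H](C)CCCC[C@@H](O[Si](C)(C)C(C)(C)C)[C@H](C)C[C@H](C)CC[C@@H](O[Si](CC)(CC)CC)CC(=O)Cc1ccccc1
F6 | step 18 | 16-O-triethylsilyl ether of 30 (Z-chloroalkene) | C=CC[C@@H](O[Si](C)(C)C(C)(C)C)[C@H](C)CCCC[C@@H](O[Si](C)(C)C(C)(C)C)[C@H](C)C[C@H](C)CC[C@@H](O[Si](CC)(CC)CC)C/C(=C\Cl)Cc1ccccc1
F7 | step 12 | (4R,5R,7R)-4-(tert-butyldimethylsilyloxy)-5,7,11-trimethyldodec-10-en-1-ol | OCCC[C@@H](O[Si](C)(C)C(C)(C)C)[C@H](C)C[C@H](C)CCC=C(C)C
F8 | step 12 | primary bromide from F7 | BrCCC[C@@H](O[Si](C)(C)C(C)(C)C)[C@H](C)C[C@H](C)CCC=C(C)C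
F9 | step 12 | Grignard reagent from F8 | Br[Mg]CCC[C@@H](O[Si](C)(C)C(C)(C)C)[C@H](C)C[C@H](C)CCC=C(C)C
F10 | step 17 | 4,4,5,5-tetramethyl-2-(3-phenylprop-1-en-2-yl)-1,3,2-dioxaborolane | C=C(Cc1ccccc1)B1OC(C)(C)C(C)(C)O1
F11 | step 17 | racemic 2-(2-benzyl-1-chloroprop-2-en-1-yl)-4,4,5,5-tetramethyl-1,3,2-dioxaborolane | C=C(Cc1ccccc1)C(Cl)B1OC(C)(C)C(C)(C)O1
F12 | step 8 | (R)-4,8-dimethylnon-7-en-1-ol | OCCC[C@H](C)CCC=C(C)C
F13 | step 8 | (R)-4,8-dimethylnon-7-enoic acid | OC(=O)CC[C@H](C)CCC=C(C)C
F14 | step 8 | (R)-4-benzyl-3-[(R)-4,8-dimethylnon-7-enoyl]oxazolidin-2-one | O=C1OC[C@@H](Cc2ccccc2)N1C(=O)CC[C@H](C)CCC=C(C)C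
F15 | step 8 | (R)-4-benzyl-3-[(2R,4R)-2,4,8-trimethylnon-7-enoyl]oxazolidin-2-one | O=C1OC[C@@H](Cc2ccccc2)N1C(=O)[C@H](C)C[C@H](C)CCC=C(C)C
A1 | alternative 1 | 4,10,16-tris-TBS-protected C18 ketone | C=CC[C@@H](O[Si](C)(C)C(C)(C)C)[C@H](C)CCCC[C@@H](O[Si](C)(C)C(C)(C)C)[C@H](C)C[C@H](C)CC[C@@H](O[Si](C)(C)C(C)(C)C)CC(=O)Cc1ccccc1
A2 | alternative 2 | 4,10,16-tris-TBS-protected terminal alkyne (C18≡C20H) | C=CC[C@@H](O[Si](C)(C)C(C)(C)C)[C@H](C)CCCC[C@@H](O[Si](C)(C)C(C)(C)C)[C@H](C)C[C@H](C)CC[C@@H](O[Si](C)(C)C(C)(C)C)CC#C
A3 | alternative 2 | E-chloroalkene (Cl cis to benzyl), tris-TBS ether | C=CC[C@@H](O[Si](C)(C)C(C)(C)C)[C@H](C)CCCC[C@@H](O[Si](C)(C)C(C)(C)C)[C@H](C)C[C@H](C)CC[C@@H](O[Si](C)(C)C(C)(C)C)C/C(=C/Cl)Cc1ccccc1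
A4 | alternative 3 | (4R,5R)-5-(tert-butyldimethylsilyloxy)-4-methyloct-7-enoic acid | C=CC[C@@H](O[Si](C)(C)C(C)(C)C)[C@H](C)CCC(=O)O
A5 | alternative 3 | (4R,5R,7R)-4-(tert-butyldimethylsilyloxy)-5,7,11-trimethyldodec-10-enoic acid | OC(=O)CC[C@@H](O[Si](C)(C)C(C)(C)C)[C@H](C)C[C@H](C)CCC=C(C)C
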